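**Plan**

- Retrosynthesis: the four ester C–O bonds are cut first (caffeoyl on O1, O3 and O5, succinyl on O4), then the C3–C4 bond of the cyclohexane, then the C4–C5 bond (vinyl ketone) and the C1–C2 bond (allylation), which leads back to (S)-malic acid.
- Enabling feature: C3 and C4 are neighbouring ring carbons of the cyclohexane that both carry oxygen on the same face, with the C5 oxygen on the opposite face; a cis-vicinal diol next to an α-oxygen is what reductive coupling of a 1,6-dialdehyde gives.
- Forward: the chain C3–C2–C1–C6–C5–C4 is built on the malic acid dioxolanone by allylation and acyl vinylation, the only carbocycle is closed by SmI2 pinacol coupling, and the esters go on afterwards (succinate on O4 first, then three caffeates).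
- Stereochemistry: C1 comes from (S)-malic acid by self-regeneration of stereocentres (allylation with retention), C5 from a Corey–Bakshi–Shibata reduction, and C3 and C4 from the pinacol step (cis through samarium binding, anti to the C5 silyloxy group).

Key step: step 10

Remark: the target is read as the 4-O-succinyl-1,3,5-tri-O-(E)-caffeoyl ester of natural (−)-quinic acid; quinic acid numbering is used for the ring (O1, O3 and O4 on one face, O5 on the other), and mono-tert-butyl succinate is taken as a purchasable reagent.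

**Route**

Step 1
Reactants: 1 (S)-malic acid; 2 pivalaldehyde
Product: 3 2-[(2S,4S)-2-tert-butyl-5-oxo-1,3-dioxolan-4-yl]acetic acid (cis)
Conditions: t-BuCHO, TsOH·H2O (cat.), H2SO4 (cat.), pentane, reflux (Dean–Stark); recrystallisation
Reagents that add atoms: pivalaldehyde 2, CC(C)(C)C=O
Why: Acid-catalysed acetalisation of the α-hydroxy acid unit (dioxolanone formation for self-regeneration of stereocentres) closes the five-membered acylal under thermodynamic control, the cis isomer predominating and crystallising, so the malic stereocentre is kept and a tert-butyl-bearing acetal centre is created to relay it.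

Step 2
Reactants: 3 2-[(2S,4S)-2-tert-butyl-5-oxo-1,3-dioxolan-4-yl]acetic acid; 4 allyl bromide
Product: 5 2-[(2S,4S)-2-tert-butyl-5-oxo-4-(prop-2-en-1-yl)-1,3-dioxolan-4-yl]acetic acid
Conditions: LiN(SiMe3)2 (2.2 equiv), THF, −78 °C; allyl bromide, −78 → −20 °C; 1 M HCl
Reagents that add atoms: allyl bromide 4, C=CCBr
Why: Enolate alkylation under self-regeneration of stereocentres: the carboxylate–enolate dianion is attacked by allyl bromide on the face away from the tert-butyl group, so allyl takes the place of the former hydrogen (net retention) and fixes the future quaternary C1.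

Step 3
Reactants: 5 2-[(2S,4S)-2-tert-butyl-5-oxo-4-(prop-2-en-1-yl)-1,3-dioxolan-4-yl]acetic acid; 6 tributyl(vinyl)stannane
Product: 8 (2S,5S)-2-tert-butyl-5-(2-oxobut-3-en-1-yl)-5-(prop-2-en-1-yl)-1,3-dioxolan-4-one, via acid chloride 7 (not isolated)
Conditions: (COCl)2, DMF (cat.), CH2Cl2, 0 °C → rt, evaporate; 6, BnPdCl(PPh3)2 (3 mol %), BHT (cat.), THF, 50 °C
Reagents that add atoms: tributyl(vinyl)stannane 6, C=C[Sn](CCCC)(CCCC)CCCC; oxalyl chloride, O=C(Cl)C(=O)Cl (supplies only the chlorine of 7)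
Why: Acid chloride formation followed by Stille acylation (palladium-catalysed coupling of an acid chloride with a vinylstannane) forms the C4–C5 bond under neutral conditions that spare the nucleophile-sensitive dioxolanone, which a vinyl Grignard reagent would attack.

Step 4
Reactants: 8 (2S,5S)-2-tert-butyl-5-(2-oxobut-3-en-1-yl)-5-(prop-2-en-1-yl)-1,3-dioxolan-4-one
Product: 9 (2S,5S)-2-tert-butyl-5-[(2R)-2-hydroxybut-3-en-1-yl]-5-(prop-2-en-1-yl)-1,3-dioxolan-4-one
Conditions: (S)-2-methyl-CBS-oxazaborolidine [(S)-1-methyl-3,3-diphenyltetrahydro-1H,3H-pyrrolo[1,2-c][1,3,2]oxazaborole] (0.3 equiv), catecholborane (1.8 equiv), toluene, −78 °C; MeOH, pH 7 buffer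
Reagents that add atoms: none
Why: Corey–Bakshi–Shibata reduction with catecholborane (the enone variant, which does not hydroborate the alkenes at −78 °C) should give the (R)-carbinol, the future C5, under catalyst control with vinyl as the larger group, and the minor C5 epimer is a diastereomer that chromatography should remove.

Step 5
Reactants: 9 (2S,5S)-2-tert-butyl-5-[(2R)-2-hydroxybut-3-en-1-yl]-5-(prop-2-en-1-yl)-1,3-dioxolan-4-one
Product: 10 (2S,5S)-2-tert-butyl-5-[(2R)-2-(tert-butyldimethylsilyloxy)but-3-en-1-yl]-5-(prop-2-en-1-yl)-1,3-dioxolan-4-one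
Conditions: TBSOTf, 2,6-lutidine, CH2Cl2, −78 °C
Reagents that add atoms: tert-butyldimethylsilyl triflate, CC(C)(C)[Si](C)(C)OS(=O)(=O)C(F)(F)F
Why: Silyl ether formation with the silyl triflate is fast in the cold and caps the γ-hydroxyl before it can lactonise onto the dioxolanone carbonyl.

Step 6
Reactants: 10 (2S,5S)-2-tert-butyl-5-[(2R)-2-(tert-butyldimethylsilyloxy)but-3-en-1-yl]-5-(prop-2-en-1-yl)-1,3-dioxolan-4-one
Product: 11 (2S,4R)-4-(tert-butyldimethylsilyloxy)-2-hydroxy-2-(prop-2-en-1-yl)hex-5-enoic acid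
Conditions: LiOH·H2O (4 equiv), THF–H2O (3:1), 0 °C → rt; 1 M HCl to pH 3 at 0 °C
Reagents that add atoms: lithium hydroxide, [Li+].[OH-] (its oxygen ends in the carboxyl group)
Why: Saponification of the acylal: hydroxide opens the dioxolanone, the hemiacetal collapses with loss of pivalaldehyde, and the tertiary α-hydroxy acid is released without touching the quaternary centre or the secondary silyl ether.

Step 7
Reactants: 11 (2S,4R)-4-(tert-butyldimethylsilyloxy)-2-hydroxy-2-(prop-2-en-1-yl)hex-5-enoic acid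
Product: 12 tert-butyl (2S,4R)-4-(tert-butyldimethylsilyloxy)-2-hydroxy-2-(prop-2-en-1-yl)hex-5-enoate
Conditions: Cl3CC(=NH)OtBu (2.5 equiv), cyclohexane–CH2Cl2, rt
Reagents that add atoms: tert-butyl 2,2,2-trichloroacetimidate, CC(C)(C)OC(=N)C(Cl)(Cl)Cl
Why: Esterification by tert-butyl transfer from the trichloroacetimidate to the carboxylate oxygen is indifferent to hindrance at the acyl carbon and, without a Lewis acid, leaves the tertiary alcohol and the silyl ether alone.

Step 8
Reactants: 12 tert-butyl (2S,4R)-4-(tert-butyldimethylsilyloxy)-2-hydroxy-2-(prop-2-en-1-yl)hex-5-enoate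
Product: 13 tert-butyl (2S,4R)-4-(tert-butyldimethylsilyloxy)-2-(prop-2-en-1-yl)-2-(triethylsilyloxy)hex-5-enoate
Conditions: TESOTf, 2,6-lutidine, CH2Cl2, 0 °C → rt
Reagents that add atoms: triethylsilyl triflate, CC[Si](CC)(CC)OS(=O)(=O)C(F)(F)F
Why: Silylation of the tertiary alcohol with the reactive silyl triflate keeps the later γ-hydroxy aldehyde from closing to a lactol, so both aldehydes stay free for the coupling.

Step 9
Reactants: 13 tert-butyl (2S,4R)-4-(tert-butyldimethylsilyloxy)-2-(prop-2-en-1-yl)-2-(triethylsilyloxy)hex-5-enoate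
Product: 15 tert-butyl (2R,4R)-4-(tert-butyldimethylsilyloxy)-5-oxo-2-(2-oxoethyl)-2-(triethylsilyloxy)pentanoate, via bis-ozonide 14 (not isolated)
Conditions: O3, CH2Cl2, −78 °C; PPh3, −78 °C → rt; short silica plug, used at once
Reagents that add atoms: ozone, [O-][O+]=O
Why: Ozonolysis with reductive work-up cleaves both terminal alkenes at once to the 1,6-dialdehyde, the silyl ethers and the tert-butyl ester being inert to ozone at −78 °C, and immediate use should avoid epimerisation of the α-silyloxy aldehyde at C5.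

Step 10
Reactants: 15 tert-butyl (2R,4R)-4-(tert-butyldimethylsilyloxy)-5-oxo-2-(2-oxoethyl)-2-(triethylsilyloxy)pentanoate
Product: 16 tert-butyl 5-O-(tert-butyldimethylsilyl)-1-O-(triethylsilyl)-(−)-quinate (3-OH and 4-OH cis to each other and to O1, trans to O5)
Conditions: SmI2 (0.1 M in THF, 3 equiv), t-BuOH (3 equiv), THF (high dilution), −78 → −20 °C; sat. aq. NH4Cl
Reagents that add atoms: none
Why: Electron transfer from divalent samarium to one aldehyde gives a samarium-bound ketyl radical that adds to the carbon of the second, samarium-coordinated aldehyde and forms the C3–C4 bond, after which a second electron gives the trivalent samarium diolate that is protonated by t-BuOH and the work-up; the closest known reaction is the SmI2 pinacol cyclisation of 1,6-dialdehydes used for cyclitols. The cyclohexane ring closes by 6-exo-trig attack of the ketyl on the C=O group. C3 and C4 should come out cis because both oxygens are held on one samarium centre in the chair-like transition state. The face is set by the C5 stereocentre: the samarium-bound diolate should form anti to the α-silyloxy group for steric and dipole reasons, which places O4 trans to O5 and O3 cis to O1. The step therefore needs cis selectivity across C3–C4 and anti selectivity to O5, and the substrate secures them through the α-silyloxy aldehyde, while the quaternary C1 cannot epimerise and its gem-disubstitution together with high dilution favours ring closure over intermolecular coupling.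

Step 11
Reactants: 16 tert-butyl 5-O-(tert-butyldimethylsilyl)-1-O-(triethylsilyl)-(−)-quinate; 17 mono-tert-butyl succinate (4-tert-butoxy-4-oxobutanoic acid)
Product: 18 tert-butyl 4-O-(4-tert-butoxy-4-oxobutanoyl)-5-O-(tert-butyldimethylsilyl)-1-O-(triethylsilyl)quinate
Conditions: 17 (1.1 equiv), N,N′-diisopropylcarbodiimide (1.1 equiv), DMAP (0.1 equiv), CH2Cl2, −20 → 0 °C
Reagents that add atoms: mono-tert-butyl succinate 17, CC(C)(C)OC(=O)CCC(=O)O
Why: Steglich esterification in the cold with one equivalent of acid should acylate the equatorial O4 hydroxyl in preference to the axial O3 hydroxyl, which is shielded 1,3-diaxially by the C1 silyloxy group, in line with the usual preference for the equatorial hydroxyl of a cyclic cis-diol (as in 3,4-diols of galactosides).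

Step 12
Reactants: 18 tert-butyl 4-O-(4-tert-butoxy-4-oxobutanoyl)-5-O-(tert-butyldimethylsilyl)-1-O-(triethylsilyl)quinate
Product: 19 tert-butyl 4-O-(4-tert-butoxy-4-oxobutanoyl)quinate (1,3,5-triol)
Conditions: HF·pyridine, pyridine, THF, 0 °C → rt
Reagents that add atoms: none
Why: Fluoride-mediated desilylation with buffered HF·pyridine removes the tertiary triethylsilyl and the secondary tert-butyldimethylsilyl ether under mildly acidic conditions, in which the esters survive and migration of the O4 acyl group to the freed neighbours is slow.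

Step 13
Reactants: 20 caffeic acid
Product: 22 (E)-3-[3,4-bis(tert-butyldimethylsilyloxy)phenyl]prop-2-enoic acid, via silyl ester 21 (not isolated)
Conditions: TBSCl (3.3 equiv), imidazole, DMF, rt; then AcOH–THF–H2O (3:1:1), rt
Reagents that add atoms: tert-butyldimethylsilyl chloride, CC(C)(C)[Si](C)(C)Cl
Why: Exhaustive silylation followed by selective hydrolysis of the labile silyl ester is the standard way to protect the catechol of caffeic acid while leaving the carboxyl group free.

Step 14
Reactants: 19 tert-butyl 4-O-(4-tert-butoxy-4-oxobutanoyl)quinate; 22 (E)-3-[3,4-bis(tert-butyldimethylsilyloxy)phenyl]prop-2-enoic acid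
Product: 24 tert-butyl 4-O-(4-tert-butoxy-4-oxobutanoyl)-1,3,5-tris-O-[(E)-3,4-bis(tert-butyldimethylsilyloxy)cinnamoyl]quinate, via caffeoyl chloride 23 (not isolated)
Conditions: 22 (6 equiv), (COCl)2, DMF (cat.), CH2Cl2, 0 °C → rt, evaporate; then 19, pyridine, DMAP (1.5 equiv), CH2Cl2, 0 °C → 40 °C
Reagents that add atoms: silyl-protected caffeic acid 22 (three acyl units), O=C(O)/C=C/c1ccc(O[Si](C)(C)C(C)(C)C)c(O[Si](C)(C)C(C)(C)C)c1; oxalyl chloride, O=C(Cl)C(=O)Cl (supplies only the chlorine of 23)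
Why: DMAP-catalysed acylation with the acid chloride should esterify the secondary O3 and O5 hydroxyls first in the cold, which removes the free neighbours of the O4 succinate before acyl migration can set in, and the tertiary O1 hydroxyl should follow on warming with excess reagent, as in known acylations of the tertiary hydroxyl of quinates.

Step 15
Reactants: 24 tert-butyl 4-O-(4-tert-butoxy-4-oxobutanoyl)-1,3,5-tris-O-[(E)-3,4-bis(tert-butyldimethylsilyloxy)cinnamoyl]quinate
Product: 26 4-O-(3-carboxypropanoyl)-1,3,5-tri-O-[(E)-caffeoyl]-(−)-quinic acid (CNP0143991.1), via hexasilyl diacid 25 (not isolated)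
Conditions: TFA–CH2Cl2 (1:1), 0 °C → rt, evaporate; then Et3N·3HF, THF, rt; reversed-phase chromatography
Reagents that add atoms: none
Why: Acidolysis of the two tert-butyl esters with trifluoroacetic acid is followed in the same flask by fluoride cleavage of the six aryl silyl ethers, neither reagent attacks the four carboxylic esters, and no free alcohol remains to which an acyl group could migrate.

**Compound list**

1 | (S)-malic acid | O=C(O)C[C@H](O)C(=O)O | starting material
2 | pivalaldehyde | CC(C)(C)C=O | starting material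
3 | 2-[(2S,4S)-2-tert-butyl-5-oxo-1,3-dioxolan-4-yl]acetic acid | OC(=O)C[C@@H]1O[C@H](C(C)(C)C)OC1=O | intermediate
4 | allyl bromide | C=CCBr | starting material
5 | 2-[(2S,4S)-2-tert-butyl-5-oxo-4-(prop-2-en-1-yl)-1,3-dioxolan-4-yl]acetic acid | OC(=O)C[C@]1(CC=C)O[C@H](C(C)(C)C)OC1=O | intermediate
6 | tributyl(vinyl)stannane | C=C[Sn](CCCC)(CCCC)CCCC | starting material
7 | 2-[(2S,4S)-2-tert-butyl-5-oxo-4-(prop-2-en-1-yl)-1,3-dioxolan-4-yl]acetyl chloride | O=C(Cl)C[C@]1(CC=C)O[C@H](C(C)(C)C)OC1=O | intermediate (not isolated)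
8 | (2S,5S)-2-tert-butyl-5-(2-oxobut-3-en-1-yl)-5-(prop-2-en-1-yl)-1,3-dioxolan-4-one | C=CC(=O)C[C@]1(CC=C)O[C@H](C(C)(C)C)OC1=O | intermediate
9 | (2S,5S)-2-tert-butyl-5-[(2R)-2-hydroxybut-3-en-1-yl]-5-(prop-2-en-1-yl)-1,3-dioxolan-4-one | C=C[C@H](O)C[C@]1(CC=C)O[C@H](C(C)(C)C)OC1=O | intermediate
10 | (2S,5S)-2-tert-butyl-5-[(2R)-2-(tert-butyldimethylsilyloxy)but-3-en-1-yl]-5-(prop-2-en-1-yl)-1,3-dioxolan-4-one | C=C[C@H](O[Si](C)(C)C(C)(C)C)C[C@]1(CC=C)O[C@H](C(C)(C)C)OC1=O | intermediate
11 | (2S,4R)-4-(tert-butyldimethylsilyloxy)-2-hydroxy-2-(prop-2-en-1-yl)hex-5-enoic acid | C=C[C@H](O[Si](C)(C)C(C)(C)C)C[C@](O)(C(=O)O)CC=C | intermediate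
12 | tert-butyl (2S,4R)-4-(tert-butyldimethylsilyloxy)-2-hydroxy-2-(prop-2-en-1-yl)hex-5-enoate | C=C[C@H](O[Si](C)(C)C(C)(C)C)C[C@](O)(C(=O)OC(C)(C)C)CC=C | intermediate
13 | tert-butyl (2S,4R)-4-(tert-butyldimethylsilyloxy)-2-(prop-2-en-1-yl)-2-(triethylsilyloxy)hex-5-enoate | C=C[C@H](O[Si](C)(C)C(C)(C)C)C[C@](O[Si](CC)(CC)CC)(C(=O)OC(C)(C)C)CC=C | intermediate
14 | bis-ozonide of 13 (both alkenes as 1,2,4-trioxolanes, epimers at the trioxolane carbons) | C1(OCOO1)[C@H](O[Si](C)(C)C(C)(C)C)C[C@](O[Si](CC)(CC)CC)(C(=O)OC(C)(C)C)CC1OCOO1 | intermediate (not isolated)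
15 | tert-butyl (2R,4R)-4-(tert-butyldimethylsilyloxy)-5-oxo-2-(2-oxoethyl)-2-(triethylsilyloxy)pentanoate | O=C[C@H](O[Si](C)(C)C(C)(C)C)C[C@](O[Si](CC)(CC)CC)(C(=O)OC(C)(C)C)CC=O | intermediate
16 | tert-butyl 5-O-(tert-butyldimethylsilyl)-1-O-(triethylsilyl)-(−)-quinate (O1, O3, O4 cis; O5 trans) | O[C@H]1[C@H](O[Si](C)(C)C(C)(C)C)C[C@](O[Si](CC)(CC)CC)(C(=O)OC(C)(C)C)C[C@H]1O | intermediate
17 | mono-tert-butyl succinate | CC(C)(C)OC(=O)CCC(=O)O | starting material
18 | tert-butyl 4-O-(4-tert-butoxy-4-oxobutanoyl)-5-O-(tert-butyldimethylsilyl)-1-O-(triethylsilyl)quinate | CC(C)(C)OC(=O)CCC(=O)O[C@H]1[C@H](O[Si](C)(C)C(C)(C)C)C[C@](O[Si](CC)(CC)CC)(C(=O)OC(C)(C)C)C[C@H]1O | intermediate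
19 | tert-butyl 4-O-(4-tert-butoxy-4-oxobutanoyl)quinate | CC(C)(C)OC(=O)CCC(=O)O[C@H]1[C@H](O)C[C@](O)(C(=O)OC(C)(C)C)C[C@H]1O | intermediate
20 | caffeic acid | O=C(O)/C=C/c1ccc(O)c(O)c1 | starting material
21 | tert-butyldimethylsilyl (E)-3-[3,4-bis(tert-butyldimethylsilyloxy)phenyl]prop-2-enoate | CC(C)(C)[Si](C)(C)OC(=O)/C=C/c1ccc(O[Si](C)(C)C(C)(C)C)c(O[Si](C)(C)C(C)(C)C)c1 | intermediate (not isolated)
22 | (E)-3-[3,4-bis(tert-butyldimethylsilyloxy)phenyl]prop-2-enoic acid | O=C(O)/C=C/c1ccc(O[Si](C)(C)C(C)(C)C)c(O[Si](C)(C)C(C)(C)C)c1 | intermediate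
23 | (E)-3-[3,4-bis(tert-butyldimethylsilyloxy)phenyl]prop-2-enoyl chloride | O=C(Cl)/C=C/c1ccc(O[Si](C)(C)C(C)(C)C)c(O[Si](C)(C)C(C)(C)C)c1 | intermediate (not isolated)
24 | tert-butyl 4-O-(4-tert-butoxy-4-oxobutanoyl)-1,3,5-tris-O-[(E)-3,4-bis(tert-butyldimethylsilyloxy)cinnamoyl]quinate | CC(C)(C)OC(=O)CCC(=O)O[C@H]1[C@H](OC(=O)/C=C/c2ccc(O[Si](C)(C)C(C)(C)C)c(O[Si](C)(C)C(C)(C)C)c2)C[C@](OC(=O)/C=C/c2ccc(O[Si](C)(C)C(C)(C)C)c(O[Si](C)(C)C(C)(C)C)c2)(C(=O)OC(C)(C)C)C[C@H]1OC(=O)/C=C/c1ccc(O[Si](C)(C)C(C)(C)C)c(O[Si](C)(C)C(C)(C)C)c1 | intermediate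
25 | 4-O-(3-carboxypropanoyl)-1,3,5-tris-O-[(E)-3,4-bis(tert-butyldimethylsilyloxy)cinnamoyl]quinic acid | O=C(O)CCC(=O)O[C@H]1[C@H](OC(=O)/C=C/c2ccc(O[Si](C)(C)C(C)(C)C)c(O[Si](C)(C)C(C)(C)C)c2)C[C@](OC(=O)/C=C/c2ccc(O[Si](C)(C)C(C)(C)C)c(O[Si](C)(C)C(C)(C)C)c2)(C(=O)O)C[C@H]1OC(=O)/C=C/c1ccc(O[Si](C)(C)C(C)(C)C)c(O[Si](C)(C)C(C)(C)C)c1 | intermediate (not isolated)
26 | 4-O-(3-carboxypropanoyl)-1,3,5-tri-O-[(E)-caffeoyl]-(−)-quinic acid | O=C(O)CCC(=O)O[C@H]1[C@H](OC(=O)/C=C/c2ccc(O)c(O)c2)C[C@](OC(=O)/C=C/c2ccc(O)c(O)c2)(C(=O)O)C[C@H]1OC(=O)/C=C/c1ccc(O)c(O)c1 | target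

**Step count and risks**

Total: 15 steps. Longest linear sequence: 14 steps (steps 1–12, 14 and 15, from (S)-malic acid); step 13 is a one-step side branch.

Most likely to fail:

1. Step 10. The ketyl addition may lose facial control (cis-diol on the face of the C5 silyloxy group, or a trans-diol). The dialdehyde may also be consumed by simple reduction or by β-elimination of the C1 silyloxy group before it cyclises. The fallback sets out from diene 13 and comes back at diol 16. Ring-closing metathesis of 13 with the second-generation Grubbs catalyst RuCl2(H2IMes)(PCy3)(=CHPh) in CH2Cl2 at 40 °C would close the same C3–C4 bond as an alkene and give tert-butyl (1S,5R)-5-(tert-butyldimethylsilyloxy)-1-(triethylsilyloxy)cyclohex-3-ene-1-carboxylate F1. Upjohn dihydroxylation (OsO4 cat., N-methylmorpholine N-oxide, acetone–water) would then add both oxygens cis and, following the usual anti preference relative to an allylic silyloxy group, on the face opposite O5, which gives 16.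

2. Step 14. Acylation of the tertiary O1 hydroxyl may stall, and the O4 succinate may migrate if capping of O3 and O5 is slow. The fallback sets out from triol 19 and comes back at target 26. Heating 19 with Meldrum's acid in toluene (100 °C) would open the reagent with each hydroxyl, the tertiary one included, to give tert-butyl 4-O-(4-tert-butoxy-4-oxobutanoyl)-1,3,5-tris-O-(carboxyacetyl)quinate F2. Knoevenagel–Doebner condensation with 3,4-dihydroxybenzaldehyde (pyridine, cat. piperidine, 50 °C) would build the three (E)-caffeoyl esters with loss of CO2 and give tert-butyl 4-O-(4-tert-butoxy-4-oxobutanoyl)-1,3,5-tri-O-[(E)-caffeoyl]quinate F3 with free catechols. TFA–CH2Cl2 would then cleave both tert-butyl esters to 26.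

3. Step 11. Site selectivity between O4 and O3 may be poor, and double acylation or DMAP-induced acyl migration may occur. The fallback sets out from diol 16 and comes back at 18. Bu2SnO in refluxing toluene would give the 3,4-O-dibutylstannylene acetal of 16 F4, in which the equatorial O4 is the more nucleophilic oxygen. Succinic anhydride would open at O4 to tert-butyl 4-O-(3-carboxypropanoyl)-5-O-(tert-butyldimethylsilyl)-1-O-(triethylsilyl)quinate F5, and tert-butyl 2,2,2-trichloroacetimidate would esterify the free carboxyl group to give 18.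

Further compounds
F1 | step 10 | tert-butyl (1S,5R)-5-(tert-butyldimethylsilyloxy)-1-(triethylsilyloxy)cyclohex-3-ene-1-carboxylate | C1=C[C@H](O[Si](C)(C)C(C)(C)C)C[C@](O[Si](CC)(CC)CC)(C(=O)OC(C)(C)C)C1
F2 | step 14 | tert-butyl 4-O-(4-tert-butoxy-4-oxobutanoyl)-1,3,5-tris-O-(carboxyacetyl)quinate | CC(C)(C)OC(=O)CCC(=O)O[C@H]1[C@H](OC(=O)CC(=O)O)C[C@](OC(=O)CC(=O)O)(C(=O)OC(C)(C)C)C[C@H]1OC(=O)CC(=O)O
F3 | step 14 | tert-butyl 4-O-(4-tert-butoxy-4-oxobutanoyl)-1,3,5-tri-O-[(E)-caffeoyl]quinate | CC(C)(C)OC(=O)CCC(=O)O[C@H]1[C@H](OC(=O)/C=C/c2ccc(O)c(O)c2)C[C@](OC(=O)/C=C/c2ccc(O)c(O)c2)(C(=O)OC(C)(C)C)C[C@H]1OC(=O)/C=C/c1ccc(O)c(O)c1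
F4 | step 11 | 3,4-O-dibutylstannylene acetal of tert-butyl 5-O-(tert-butyldimethylsilyl)-1-O-(triethylsilyl)quinate | CCCC[Sn]1(CCCC)O[C@H]2[C@H](O[Si](C)(C)C(C)(C)C)C[C@](O[Si](CC)(CC)CC)(C(=O)OC(C)(C)C)C[C@H]2O1
F5 | step 11 | tert-butyl 4-O-(3-carboxypropanoyl)-5-O-(tert-butyldimethylsilyl)-1-O-(triethylsilyl)quinate | O=C(O)CCC(=O)O[C@H]1[C@H](O[Si](C)(C)C(C)(C)C)C[C@](O[Si](CC)(CC)CC)(C(=O)OC(C)(C)C)C[C@H]1O
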